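## The problem

Target 17 is a 2,3-dihydrobenzofuran: a benzene ring (C3a to C7a) fused to a five-membered ring O1–C2–C3. C2 carries a 3-oxoprop-1-en-2-yl group (an α-substituted acrolein), C3 an isovalerate trans to it, and C5 an (R)-1-hydroxyethyl group esterified with (R)-2-methylbutanoic acid 10.

Only C2 and C3 are neighbours and can control each other, and only while C3 is still epimerisable, that is, before it carries its oxygen. The carbinol carbon on C5 and the α-carbon of the acid are too remote and must come from a reagent and from the chiral pool.

The C3 acyloxy group is benzylic and sits next to C2–H, so acid or base can expel isovaleric acid and leave an aromatic benzofuran. In 17 this C2–H is also γ to the aldehyde. The acrolein is a Michael acceptor, the C5 side-chain ester is a p-alkoxybenzylic ester that ionises with acid, and two different acyl groups must end up on two secondary benzylic oxygens.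

Two features open the structure. The oxygen on C3 can come from a Baeyer–Villiger oxidation, so C3 may first be a carbon between the arene and an isobutyl ketone, which is the substitution pattern of a donor/acceptor carbene. And C2–H lies five atoms from C3 along C3–C3a–C7a–O1–C2, is α to O1, and is allylic to the alkene that later becomes the acrolein. C2–C3 can therefore be made by carbene insertion into an ether C–H bond, which closes the dihydrofuran ring.

## Retrosynthesis

The aldehyde is removed first. Taking the acrolein C=O back to a methyl group leads through the allylic alcohol 16 to the isopropenyl compound 15. Carrying an oxygenated three-carbon unit through the synthesis would expose an allylic ether or an enal to carbenes, peroxides and bases, whereas an isopropenyl group only has to survive. 15 lacks the most reactive function of 17. The forward steps must oxidise the methyl group and not C2–H, and must finish without base.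

Next the C3–O bond is cut by removing the oxygen from between C3 and the acyl carbon, so 15 becomes the isobutyl ketone 14. The neighbouring cut, at the ester C(=O)–O bond, would lead to a free trans-3-hydroxy-2,3-dihydrobenzofuran, which dehydrates easily to a benzofuran and would still need acylation. The ketone is also the group that makes C3 epimerisable and makes the next cut possible. The Baeyer–Villiger step must migrate the secondary benzylic C3 (not the primary CH2) with retention and must leave the 1,1-disubstituted alkene alone. That rules out peracids and calls for a silyl peroxide under Lewis acid catalysis.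

The key cut is C2–C3. It opens the dihydrofuran ring of 14 to the aryl diazo ketone 12, where C3 is the diazo carbon and C2 the CH2 of a 2-methylallyl ether. Cutting O1–C2 or C3–C3a would need an open chain with both stereocentres already in place. The C–H insertion makes the ring, the bond and both stereocentres from a precursor that is flat at both carbons. The forward step needs a chiral dirhodium carboxylate to choose one of two diastereotopic hydrogens, insertion must beat addition to the alkene, and base in the same flask must bring C3 to trans. The cis ketone 13 formed first is not isolated.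

The C5 side chain of 12 already has its final form, the (R)-2-methylbutanoate. An ester at this remote site does not interfere with the carbene, the amidine base or the silyl peroxide. It saves a silyl protection and a fluoride deprotection (the latter would fall on a base-sensitive 3-acyloxy compound) and leaves only oxidations after the key step.

12 is cut at the C=N2 bond: diazo transfer to the benzyl ketone 11, whose methylene between arene and carbonyl is the only acidic position. 11 is cut at the ester C–O bond to the alcohol 9 and the acid 10. Acyl transfer to oxygen leaves both stereocentres untouched.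

The ketone 9 is cut between the carbonyl carbon and the isobutyl CH2, giving the Grignard reagent 8 and the N-methoxy-N-methylamide 7, which comes from the methyl ester 6. The amide stops the addition at the ketone. The free carbinol travels as its magnesium alkoxide, so no protecting group is needed here either.

The carbinol stereocentre of 6 is traced to the aryl methyl ketone 5 by asymmetric transfer hydrogenation, reagent control on a flat precursor. 5 is cut at the ether O–CH2 bond to the phenol 3 and the allylic chloride 4. 3 is cut at the aryl–acetyl bond to the commercial ester 1 and acetyl chloride 2; the free phenol directs acylation to its para position, the later C5. Acylation comes before etherification because an allyl ether would not survive the Lewis acid. Reduction comes after etherification because a ketone bearing a phenolate is a poor substrate for transfer hydrogenation.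

## Roads not taken

Alternative 1: Here the benzene ring is made last. C3a–C4 and C5–C6 are cut, giving the fused pyranone (2S,3S)-3-(triethylsilyloxy)-2-[2-(triethylsilyloxy)propan-2-yl]-2,3-dihydro-4H-furo[3,2-c]pyran-4-one A1 and but-3-yn-2-one A2. Heating the two should give a bridged Diels–Alder adduct that decarboxylates to 1-[(2S,3S)-3-(triethylsilyloxy)-2-[2-(triethylsilyloxy)propan-2-yl]-2,3-dihydro-1-benzofuran-5-yl]ethan-1-one A3.
- Merits: the acetyl group reaches C5 through the polarity of the cycloaddition (the enol-ether carbon C3a of A1 bonds to the unsubstituted alkyne carbon of A2), with no aromatic substitution. The C3 oxygen is present from the start, so no Baeyer–Villiger step is needed.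
- Weak points: both ring stereocentres must be built into A1 beforehand, so the stereochemical problem is moved and not solved. 2-Pyranones react with alkynes only at high temperature, where a 3-silyloxy-2,3-dihydrofuran can eliminate its silyloxy group and aromatise. After A3 there remain differentiation of two silyl ethers, acylation at C3, dehydration of the tertiary alcohol, asymmetric reduction, esterification and allylic oxidation.
- Comparison: this road is better in avoiding diazo compounds and the need for an alkene-sparing oxidation. The chosen plan sets against it that ring, C2–C3 bond and both ring stereocentres arise in one catalytic step from a precursor made by routine reactions, and that three steps follow the ring closure where this road needs about seven.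

Alternative 2: C3a–C3 and O1–C2 are cut, giving 4-(2-methyl-1,3-dioxolan-2-yl)phenol A4 and (S)-3,3-dimethyloxirane-2-carbaldehyde A5. The bromomagnesium phenoxide of A4 should add through its ortho carbon to the formyl group of A5 within a magnesium chelate. A carbonate base in an alcohol solvent should then let the phenoxide oxygen open the epoxide at the secondary carbon with inversion (5-exo), giving (2S,3S)-2-(2-hydroxypropan-2-yl)-5-(2-methyl-1,3-dioxolan-2-yl)-2,3-dihydro-1-benzofuran-3-ol A6.
- Merits: it is very convergent and uses two small fragments. The absolute configuration of C2 comes from a reliable asymmetric epoxidation, C3 is already an alcohol, and the future alkene is hidden as a tertiary alcohol, so no oxidation has to spare it. In these respects, and especially in the source of absolute configuration, it is as good as or better than the chosen plan.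
- Weak points: C3 is formed as a carbinol by addition to an α-epoxy aldehyde. Its facial selectivity (chelate against Felkin) is not secure and cannot be corrected by equilibration. The intermediate o-hydroxybenzyl alcohol is prone to quinone methide formation, and the para ketal lowers the nucleophilicity of the ortho carbon. After A6 come selective acylation at C3, dehydration of the tertiary alcohol next to the elimination-prone acyloxy group, ketal removal, asymmetric reduction, esterification and allylic oxidation.
- Comparison: the chosen plan answers with thermodynamic control of the trans relationship (C3 is a ketone α-carbon in 14) and a shorter endgame.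

Alternative 3: O1–C7a and C3a–C3 are cut, giving the aryne released by fluoride from 2-(trimethylsilyl)phenyl trifluoromethanesulfonate A7, and (R)-2-hydroxy-3-methyl-3-(triethylsilyloxy)butanal A8. The hydroxyl oxygen should add to the aryne and the aryl anion so formed should close onto the formyl group, giving (2S,3S)-2-[2-(triethylsilyloxy)propan-2-yl]-2,3-dihydro-1-benzofuran-3-ol A9.
- Merits: it is the shortest construction of the bicyclic core of the four plans, needs no transition metal, and takes C2 unchanged from A8.
- Weak points: A9 has no carbon at C5. Either a Friedel–Crafts acetylation must be run on a molecule with an acid-labile benzylic oxygen, or an unsymmetrical acetyl-substituted aryne must be used with no control over which aryne carbon takes the oxygen. A8 is an enolisable α-hydroxy aldehyde that can racemise and dimerise under basic fluoride conditions. The cis/trans outcome at C3 of the anionic ring closure is not predictable and not correctable, and the aryne can also arylate the product alcohol.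
- Comparison: this road reaches the ring in fewer steps than the chosen plan. But the C5 side chain, which the chosen plan carries from step 1, becomes the problem, and the endgame is the longest.

Key step: step 8

Assumption: Rh2(R-PTTL)4 (dirhodium tetrakis[N-phthaloyl-(R)-tert-leucinate]) is taken to select the C2–H that leads to (2S)-configured 14; should it select the other hydrogen, the mirror-image catalyst Rh2(S-PTTL)4 is used and nothing else changes.

Assumption: methyl ester 1 is taken as a purchased material; it is otherwise one Fischer esterification from 2-hydroxyphenylacetic acid.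

## Steps

Step 1
Reactants: 1 methyl 2-(2-hydroxyphenyl)acetate; 2 acetyl chloride
Product: 3 methyl 2-(5-acetyl-2-hydroxyphenyl)acetate
Conditions: AlCl3 (3 equiv), CH2Cl2, 0 °C to rt; aq. HCl
Reagents that add atoms: none
Why: Friedel–Crafts acylation (any O-acetate formed first goes on by Fries rearrangement); the aluminium phenoxide directs to its para position, as in acetylations of other 2-substituted phenols, while the one open ortho position is crowded by the oxygen–aluminium group. The side-chain CH2 is meta to the reacting carbon and the ester is tied up by the Lewis acid.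

Step 2
Reactants: 3 methyl 2-(5-acetyl-2-hydroxyphenyl)acetate; 4 3-chloro-2-methylprop-1-ene
Product: 5 methyl 2-[5-acetyl-2-(2-methylallyloxy)phenyl]acetate
Conditions: K2CO3, NaI (cat.), DMF, 60 °C
Reagents that add atoms: none
Why: Williamson ether synthesis; the p-acyl phenol is fully deprotonated by carbonate and is alkylated at oxygen by the allylic chloride (iodide catalysis), while the ester and ketone α-positions are far too weakly acidic to compete.

Step 3
Reactants: 5 methyl 2-[5-acetyl-2-(2-methylallyloxy)phenyl]acetate
Product: 6 methyl 2-[5-[(1R)-1-hydroxyethyl]-2-(2-methylallyloxy)phenyl]acetate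
Conditions: RuCl(p-cymene)[(R,R)-TsDPEN] (1 mol %), HCO2H/Et3N 5:2, 30 °C
Reagents that add atoms: none
Why: Noyori asymmetric transfer hydrogenation (TsDPEN = N-tosyl-1,2-diphenylethane-1,2-diamine); hydride and proton pass from Ru–H/N–H to the aryl methyl ketone in an outer-sphere six-membered transition state, and the (R,R) ligand gives the (R) carbinol as with other acetophenones. The coordinatively saturated hydride does not bind the alkene, the ester is inert, and formic acid makes the reduction irreversible for this electron-rich ketone.

Step 4
Reactants: 6 methyl 2-[5-[(1R)-1-hydroxyethyl]-2-(2-methylallyloxy)phenyl]acetate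
Product: 7 2-[5-[(1R)-1-hydroxyethyl]-2-(2-methylallyloxy)phenyl]-N-methoxy-N-methylacetamide
Conditions: MeNH(OMe)·HCl, i-PrMgCl (excess), THF, −20 to 0 °C; aq. NH4Cl
Reagents that add atoms: N,O-dimethylhydroxylamine hydrochloride, CNOC.Cl
Why: Weinreb amide formation by aminolysis of the methyl ester with the chloromagnesium amide made in the flask; one further equivalent of the Grignard base turns the carbinol into an inert magnesium alkoxide, so no protecting group is needed.

Step 5
Reactants: 7 2-[5-[(1R)-1-hydroxyethyl]-2-(2-methylallyloxy)phenyl]-N-methoxy-N-methylacetamide; 8 isobutylmagnesium bromide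
Product: 9 1-[5-[(1R)-1-hydroxyethyl]-2-(2-methylallyloxy)phenyl]-4-methylpentan-2-one
Conditions: 8 (3 equiv), THF, −20 to 0 °C; aq. NH4Cl
Reagents that add atoms: none
Why: Weinreb ketone synthesis; the first equivalent deprotonates the alcohol, the next adds to the amide, and the five-membered magnesium chelate holds until work-up, so no tertiary alcohol forms.

Step 6
Reactants: 9 1-[5-[(1R)-1-hydroxyethyl]-2-(2-methylallyloxy)phenyl]-4-methylpentan-2-one; 10 (R)-2-methylbutanoic acid
Product: 11 (1R)-1-[4-(2-methylallyloxy)-3-(4-methyl-2-oxopentyl)phenyl]ethyl (2R)-2-methylbutanoate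
Conditions: DCC, 4-(dimethylamino)pyridine (cat.), CH2Cl2, 0 °C to rt
Reagents that add atoms: none
Why: Steglich esterification; acyl transfer to oxygen leaves the carbinol configuration untouched, an α-alkyl acid does not racemise appreciably through the acylpyridinium at this temperature, and the neutral medium spares the acid-sensitive p-alkoxybenzylic alcohol.

Step 7
Reactants: 11 (1R)-1-[4-(2-methylallyloxy)-3-(4-methyl-2-oxopentyl)phenyl]ethyl (2R)-2-methylbutanoate
Product: 12 (1R)-1-[3-(1-diazo-4-methyl-2-oxopentyl)-4-(2-methylallyloxy)phenyl]ethyl (2R)-2-methylbutanoate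
Conditions: p-ABSA, DBU, MeCN, 0 °C to rt
Reagents that add atoms: 4-acetamidobenzenesulfonyl azide (p-ABSA), CC(=O)Nc1ccc(cc1)S(=O)(=O)N=[N+]=[N-]
Why: Regitz diazo transfer; the amidine base (DBU, 1,8-diazabicyclo[5.4.0]undec-7-ene) deprotonates only the methylene between arene and carbonyl, not the isobutyl CH2 or the ester α-CH. The diazo ketone is kept cold and used at once.

Step 8
Reactants: 12 (1R)-1-[3-(1-diazo-4-methyl-2-oxopentyl)-4-(2-methylallyloxy)phenyl]ethyl (2R)-2-methylbutanoate
Product: 14 (1R)-1-[(2S,3S)-3-(3-methylbutanoyl)-2-(prop-1-en-2-yl)-2,3-dihydro-1-benzofuran-5-yl]ethyl (2R)-2-methylbutanoate, via cis-ketone 13 (not isolated)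
Conditions: Rh2(R-PTTL)4 (1 mol %), toluene, −40 to 0 °C, slow addition of 12; then 1,8-diazabicyclo[5.4.0]undec-7-ene (DBU), rt, argon
Reagents that add atoms: none
Why: Rh2(R-PTTL)4 expels N2 from 12 to give a dirhodium-bound donor/acceptor carbene at the future C3 (aryl donor, acyl acceptor), which inserts into one of the two diastereotopic O–CH2 hydrogens five atoms away through a concerted, hydride-transfer-like three-centre transition state and so forms C2–C3. The closest known reaction type is the enantioselective intramolecular 1,5-C–H insertion of 2-alkoxyphenyl diazoacetates and of α-aryl-α-diazo ketones under chiral dirhodium carboxylates, which gives 2,3-disubstituted 2,3-dihydrobenzofurans and α-aryl cyclopentanones. The dihydrofuran ring closes as a five-membered ring by 1,5-insertion, with the C3a–C7a–O1 unit of the benzene ring holding carbene and C–H bond together. C2 is set by the catalyst: the phthalimido walls of the four tert-leucinate ligands let only one of the diastereotopic hydrogens reach the carbene, and the remote stereocentres on the C5 side chain have no say. C3 is expected to form mainly cis (13) and is then set by the substrate: DBU enolises the ketone and the equilibrium should lie with trans-14, where isopropenyl and acyl avoid each other, while C2 stays untouched because ring-opening β-elimination of the phenoxide from the exocyclic enolate would be the reverse of a disfavoured 5-endo closure. The step needs insertion to beat cyclopropanation of the methallyl alkene, insertion into the isobutyl methyl groups and any 1,2-shift. The substrate secures this because the targeted C–H bond is both α to oxygen and allylic and sits in the 1,5-relationship on a rigid ortho-phenylene tether, whereas the alkene could only give a strained cyclopropa[c]chromene, the isobutyl C–H bonds within reach are primary, and the carbene carbon has no β-hydrogen.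

Step 9
Reactants: 14 (1R)-1-[(2S,3S)-3-(3-methylbutanoyl)-2-(prop-1-en-2-yl)-2,3-dihydro-1-benzofuran-5-yl]ethyl (2R)-2-methylbutanoate
Product: 15 (1R)-1-[(2R,3S)-3-(3-methylbutanoyloxy)-2-(prop-1-en-2-yl)-2,3-dihydro-1-benzofuran-5-yl]ethyl (2R)-2-methylbutanoate
Conditions: (Me3SiO)2, SnCl4 (0.3 equiv), trans-cyclohexane-1,2-diamine (0.3 equiv), 4 Å MS, CH2Cl2, −20 °C to rt
Reagents that add atoms: bis(trimethylsilyl) peroxide, C[Si](C)(C)OO[Si](C)(C)C
Why: Baeyer–Villiger oxidation with a silyl peroxide under Lewis acid catalysis; in the Criegee intermediate the secondary benzylic C3 should migrate in preference to the primary isobutyl CH2, with retention, so the isovalerate arrives complete and trans (the descriptor at C2 changes from S to R only because the priorities change). The silyl peroxide is no epoxidising agent, so the isopropenyl group should survive, and the diamine-tempered tin Lewis acid at low temperature limits ionisation of the benzylic esters.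

Step 10
Reactants: 15 (1R)-1-[(2R,3S)-3-(3-methylbutanoyloxy)-2-(prop-1-en-2-yl)-2,3-dihydro-1-benzofuran-5-yl]ethyl (2R)-2-methylbutanoate
Product: 16 (1R)-1-[(2R,3S)-2-(3-hydroxyprop-1-en-2-yl)-3-(3-methylbutanoyloxy)-2,3-dihydro-1-benzofuran-5-yl]ethyl (2R)-2-methylbutanoate
Conditions: SeO2 (0.5 equiv), t-BuOOH, CH2Cl2, 0 °C to rt
Reagents that add atoms: selenium dioxide, O=[Se]=O (transfers the oxygen atom); tert-butyl hydroperoxide, CC(C)(C)OO (re-forms SeO2 and is the net oxygen source)
Why: SeO2 allylic oxidation (ene reaction at the terminal CH2, then [2,3]-sigmatropic shift); the methyl hydrogens are the accessible allylic hydrogens, while C2–H is hindered and inductively deactivated by O1 and the neighbouring acyloxy group. Isopropenyl groups on ring carbons are commonly oxidised this way, and any enal formed by further oxidation is the target itself and is carried on.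

Step 11
Reactants: 16 (1R)-1-[(2R,3S)-2-(3-hydroxyprop-1-en-2-yl)-3-(3-methylbutanoyloxy)-2,3-dihydro-1-benzofuran-5-yl]ethyl (2R)-2-methylbutanoate
Product: 17 (1R)-1-[(2R,3S)-3-(3-methylbutanoyloxy)-2-(3-oxoprop-1-en-2-yl)-2,3-dihydro-1-benzofuran-5-yl]ethyl (2R)-2-methylbutanoate
Conditions: MnO2 (activated, excess), CH2Cl2, rt
Reagents that add atoms: none
Why: MnO2 oxidation of a primary allylic alcohol to the enal; the oxidant is neutral and heterogeneous, which matters because base would remove the now acidic C2–H and expel the C3 isovalerate to give a benzofuran.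

## Compound list

1 | methyl 2-(2-hydroxyphenyl)acetate | COC(=O)Cc1ccccc1O | starting material
2 | acetyl chloride | CC(=O)Cl | starting material
3 | methyl 2-(5-acetyl-2-hydroxyphenyl)acetate | COC(=O)Cc1cc(C(C)=O)ccc1O | intermediate
4 | 3-chloro-2-methylprop-1-ene | C=C(C)CCl | starting material
5 | methyl 2-[5-acetyl-2-(2-methylallyloxy)phenyl]acetate | COC(=O)Cc1cc(C(C)=O)ccc1OCC(C)=C | intermediate
6 | methyl 2-[5-[(1R)-1-hydroxyethyl]-2-(2-methylallyloxy)phenyl]acetate | COC(=O)Cc1cc([C@@H](C)O)ccc1OCC(C)=C | intermediate
7 | 2-[5-[(1R)-1-hydroxyethyl]-2-(2-methylallyloxy)phenyl]-N-methoxy-N-methylacetamide | CON(C)C(=O)Cc1cc([C@@H](C)O)ccc1OCC(C)=C | intermediate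
8 | isobutylmagnesium bromide | CC(C)C[Mg]Br | starting material
9 | 1-[5-[(1R)-1-hydroxyethyl]-2-(2-methylallyloxy)phenyl]-4-methylpentan-2-one | CC(C)CC(=O)Cc1cc([C@@H](C)O)ccc1OCC(C)=C | intermediate
10 | (R)-2-methylbutanoic acid | CC[C@@H](C)C(=O)O | starting material
11 | (1R)-1-[4-(2-methylallyloxy)-3-(4-methyl-2-oxopentyl)phenyl]ethyl (2R)-2-methylbutanoate | CC(C)CC(=O)Cc1cc([C@@H](C)OC(=O)[C@H](C)CC)ccc1OCC(C)=C | intermediate
12 | (1R)-1-[3-(1-diazo-4-methyl-2-oxopentyl)-4-(2-methylallyloxy)phenyl]ethyl (2R)-2-methylbutanoate | CC(C)CC(=O)C(=[N+]=[N-])c1cc([C@@H](C)OC(=O)[C@H](C)CC)ccc1OCC(C)=C | intermediate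
13 | (1R)-1-[(2S,3R)-3-(3-methylbutanoyl)-2-(prop-1-en-2-yl)-2,3-dihydro-1-benzofuran-5-yl]ethyl (2R)-2-methylbutanoate (cis ketone, not isolated) | C=C(C)[C@H]1Oc2ccc([C@@H](C)OC(=O)[C@H](C)CC)cc2[C@H]1C(=O)CC(C)C | intermediate
14 | (1R)-1-[(2S,3S)-3-(3-methylbutanoyl)-2-(prop-1-en-2-yl)-2,3-dihydro-1-benzofuran-5-yl]ethyl (2R)-2-methylbutanoate | C=C(C)[C@H]1Oc2ccc([C@@H](C)OC(=O)[C@H](C)CC)cc2[C@@H]1C(=O)CC(C)C | intermediate
15 | (1R)-1-[(2R,3S)-3-(3-methylbutanoyloxy)-2-(prop-1-en-2-yl)-2,3-dihydro-1-benzofuran-5-yl]ethyl (2R)-2-methylbutanoate | C=C(C)[C@H]1Oc2ccc([C@@H](C)OC(=O)[C@H](C)CC)cc2[C@@H]1OC(=O)CC(C)C | intermediate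
16 | (1R)-1-[(2R,3S)-2-(3-hydroxyprop-1-en-2-yl)-3-(3-methylbutanoyloxy)-2,3-dihydro-1-benzofuran-5-yl]ethyl (2R)-2-methylbutanoate | C=C(CO)[C@H]1Oc2ccc([C@@H](C)OC(=O)[C@H](C)CC)cc2[C@@H]1OC(=O)CC(C)C | intermediate
17 | (1R)-1-[(2R,3S)-3-(3-methylbutanoyloxy)-2-(3-oxoprop-1-en-2-yl)-2,3-dihydro-1-benzofuran-5-yl]ethyl (2R)-2-methylbutanoate | C=C(C=O)[C@H]1Oc2ccc([C@@H](C)OC(=O)[C@H](C)CC)cc2[C@@H]1OC(=O)CC(C)C | target

## Step count and least certain steps

Total step count: 11. Longest linear sequence: 11 steps (1 to 17); the route is fully linear, with 2, 4, 8 and 10 entering as purchased reagents.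

Step 8 (key step).
- What may go wrong: addition of the carbene to the methallyl double bond in competition with C–H insertion; slow intramolecular dipolar cycloaddition of the diazo group to the same alkene while 12 is handled; and incomplete discrimination between the two diastereotopic hydrogens, which the remote stereocentres would turn into a diastereomer mixture that is hard to separate.
- Fallback: the alkene is removed before the carbene is made. It sets out from 11 and returns at 14. Mukaiyama hydration of 11 (Co(acac)2, PhSiH3, O2, THF) should give the tertiary alcohol (1R)-1-[4-(2-hydroxy-2-methylpropoxy)-3-(4-methyl-2-oxopentyl)phenyl]ethyl (2R)-2-methylbutanoate F1. N-(Trimethylsilyl)imidazole in CH2Cl2 converts it into the silyl ether (1R)-1-[3-(4-methyl-2-oxopentyl)-4-[2-methyl-2-(trimethylsilyloxy)propoxy]phenyl]ethyl (2R)-2-methylbutanoate F2, which keeps the hydroxyl from O–H insertion. Diazo transfer as in step 7 gives (1R)-1-[3-(1-diazo-4-methyl-2-oxopentyl)-4-[2-methyl-2-(trimethylsilyloxy)propoxy]phenyl]ethyl (2R)-2-methylbutanoate F3. Rh2(PTTL)4 (enantiomer as required for the S configuration at C2) and then DBU should give (1R)-1-[(2S,3S)-3-(3-methylbutanoyl)-2-[2-(trimethylsilyloxy)propan-2-yl]-2,3-dihydro-1-benzofuran-5-yl]ethyl (2R)-2-methylbutanoate F4 by insertion into the ether CH2, now the only activated C–H bond in reach and with no π bond to compete. Aqueous acetic acid in THF frees the alcohol (1R)-1-[(2S,3S)-2-(2-hydroxypropan-2-yl)-3-(3-methylbutanoyl)-2,3-dihydro-1-benzofuran-5-yl]ethyl (2R)-2-methylbutanoate F5, and the Burgess reagent in warm toluene dehydrates it towards the methyl groups to 14.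
- Price: five extra steps, and a C–H bond that is no longer allylic and lies next to a fully substituted carbon.

Step 9.
- What may go wrong: ionisation of the p-alkoxybenzylic ester on the C5 side chain, or of the newly formed benzylic isovalerate at C3, by the tin Lewis acid (loss of configuration, elimination towards a styrene or a benzofuran); or slow oxidation of the hindered open-chain ketone. Migration of the isobutyl CH2 is a lesser concern.
- Fallback: the alkene is masked and a buffered protic peracid is used. It runs from 14 to 15. Mukaiyama hydration of 14 (Co(acac)2, PhSiH3, O2) gives the hydroxy ketone F5 already described. CF3CO3H, made from (CF3CO)2O and urea–hydrogen peroxide and buffered with Na2HPO4 in CH2Cl2, should then give (1R)-1-[(2S,3S)-2-(2-hydroxypropan-2-yl)-3-(3-methylbutanoyloxy)-2,3-dihydro-1-benzofuran-5-yl]ethyl (2R)-2-methylbutanoate F6 by the ordinary Baeyer–Villiger reaction, with no alkene left to epoxidise. Burgess dehydration returns 15.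

Step 10.
- What may go wrong: ene reaction through C2–H instead of a methyl hydrogen (oxidation at the ring carbon and ring opening); over-oxidation; or slow conversion of the 1,1-disubstituted alkene, with elimination of isovaleric acid on long exposure.
- Fallback: oxygen is delivered to the alkene and then shifted. It runs from 15 to 16. Epoxidation with mCPBA/NaHCO3 in CH2Cl2 gives (1R)-1-[(2S,3S)-3-(3-methylbutanoyloxy)-2-(2-methyloxiran-2-yl)-2,3-dihydro-1-benzofuran-5-yl]ethyl (2R)-2-methylbutanoate F7 (either epimer at the oxirane carbon serves). Me3SiOTf and DBU in toluene at low temperature isomerise it to the allyl silyl ether (1R)-1-[(2R,3S)-3-(3-methylbutanoyloxy)-2-[3-(trimethylsilyloxy)prop-1-en-2-yl]-2,3-dihydro-1-benzofuran-5-yl]ethyl (2R)-2-methylbutanoate F8, the amidine taking a proton from the unhindered methyl group. Dilute aqueous citric acid then gives 16.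

Step 1.
- What may go wrong: acylation at oxygen without complete migration to carbon; some attack ortho to the hydroxyl; and lactonisation of the hydroxy ester to a benzofuranone under the Lewis acid.
- Fallback: the phenol is capped before acylation. It runs from 1 to 3. Methylation of 1 (MeI, K2CO3, acetone) gives methyl 2-(2-methoxyphenyl)acetate F9. AcCl/AlCl3 in CH2Cl2 acylates para to the methoxy group to give methyl 2-(5-acetyl-2-methoxyphenyl)acetate F10. BBr3 in CH2Cl2 at low temperature cleaves the aryl methyl ether to 3.

## Further compounds

F1 | step 8 | (1R)-1-[4-(2-hydroxy-2-methylpropoxy)-3-(4-methyl-2-oxopentyl)phenyl]ethyl (2R)-2-methylbutanoate | CC(C)CC(=O)Cc1cc([C@@H](C)OC(=O)[C@H](C)CC)ccc1OCC(C)(C)O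
F2 | step 8 | (1R)-1-[3-(4-methyl-2-oxopentyl)-4-[2-methyl-2-(trimethylsilyloxy)propoxy]phenyl]ethyl (2R)-2-methylbutanoate | CC(C)CC(=O)Cc1cc([C@@H](C)OC(=O)[C@H](C)CC)ccc1OCC(C)(C)O[Si](C)(C)C
F3 | step 8 | (1R)-1-[3-(1-diazo-4-methyl-2-oxopentyl)-4-[2-methyl-2-(trimethylsilyloxy)propoxy]phenyl]ethyl (2R)-2-methylbutanoate | CC(C)CC(=O)C(=[N+]=[N-])c1cc([C@@H](C)OC(=O)[C@H](C)CC)ccc1OCC(C)(C)O[Si](C)(C)C
F4 | step 8 | (1R)-1-[(2S,3S)-3-(3-methylbutanoyl)-2-[2-(trimethylsilyloxy)propan-2-yl]-2,3-dihydro-1-benzofuran-5-yl]ethyl (2R)-2-methylbutanoate | CC(C)(O[Si](C)(C)C)[C@H]1Oc2ccc([C@@H](C)OC(=O)[C@H](C)CC)cc2[C@@H]1C(=O)CC(C)C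
F5 | step 8 | (1R)-1-[(2S,3S)-2-(2-hydroxypropan-2-yl)-3-(3-methylbutanoyl)-2,3-dihydro-1-benzofuran-5-yl]ethyl (2R)-2-methylbutanoate | CC(C)(O)[C@H]1Oc2ccc([C@@H](C)OC(=O)[C@H](C)CC)cc2[C@@H]1C(=O)CC(C)C
F6 | step 9 | (1R)-1-[(2S,3S)-2-(2-hydroxypropan-2-yl)-3-(3-methylbutanoyloxy)-2,3-dihydro-1-benzofuran-5-yl]ethyl (2R)-2-methylbutanoate | CC(C)(O)[C@H]1Oc2ccc([C@@H](C)OC(=O)[C@H](C)CC)cc2[C@@H]1OC(=O)CC(C)C
F7 | step 10 | (1R)-1-[(2S,3S)-3-(3-methylbutanoyloxy)-2-(2-methyloxiran-2-yl)-2,3-dihydro-1-benzofuran-5-yl]ethyl (2R)-2-methylbutanoate | CC3(CO3)[C@H]1Oc2ccc([C@@H](C)OC(=O)[C@H](C)CC)cc2[C@@H]1OC(=O)CC(C)C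
F8 | step 10 | (1R)-1-[(2R,3S)-3-(3-methylbutanoyloxy)-2-[3-(trimethylsilyloxy)prop-1-en-2-yl]-2,3-dihydro-1-benzofuran-5-yl]ethyl (2R)-2-methylbutanoate | C=C(CO[Si](C)(C)C)[C@H]1Oc2ccc([C@@H](C)OC(=O)[C@H](C)CC)cc2[C@@H]1OC(=O)CC(C)C
F9 | step 1 | methyl 2-(2-methoxyphenyl)acetate | COC(=O)Cc1ccccc1OC
F10 | step 1 | methyl 2-(5-acetyl-2-methoxyphenyl)acetate | COC(=O)Cc1cc(C(C)=O)ccc1OC
A1 | alternative 1 | (2S,3S)-3-(triethylsilyloxy)-2-[2-(triethylsilyloxy)propan-2-yl]-2,3-dihydro-4H-furo[3,2-c]pyran-4-one | CC(C)(O[Si](CC)(CC)CC)[C@H]1OC2=C(C(=O)OC=C2)[C@@H]1O[Si](CC)(CC)CC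
A2 | alternative 1 | but-3-yn-2-one | C#CC(C)=O
A3 | alternative 1 | 1-[(2S,3S)-3-(triethylsilyloxy)-2-[2-(triethylsilyloxy)propan-2-yl]-2,3-dihydro-1-benzofuran-5-yl]ethan-1-one | CC(C)(O[Si](CC)(CC)CC)[C@H]1Oc2ccc(C(C)=O)cc2[C@@H]1O[Si](CC)(CC)CC
A4 | alternative 2 | 4-(2-methyl-1,3-dioxolan-2-yl)phenol | CC1(OCCO1)c1ccc(O)cc1
A5 | alternative 2 | (S)-3,3-dimethyloxirane-2-carbaldehyde | O=C[C@H]1OC1(C)C
A6 | alternative 2 | (2S,3S)-2-(2-hydroxypropan-2-yl)-5-(2-methyl-1,3-dioxolan-2-yl)-2,3-dihydro-1-benzofuran-3-ol | CC(C)(O)[C@H]1Oc2ccc(C3(C)OCCO3)cc2[C@@H]1O
A7 | alternative 3 | 2-(trimethylsilyl)phenyl trifluoromethanesulfonate | C[Si](C)(C)c1ccccc1OS(=O)(=O)C(F)(F)F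
A8 | alternative 3 | (R)-2-hydroxy-3-methyl-3-(triethylsilyloxy)butanal | CC(C)(O[Si](CC)(CC)CC)[C@H](C=O)O
A9 | alternative 3 | (2S,3S)-2-[2-(triethylsilyloxy)propan-2-yl]-2,3-dihydro-1-benzofuran-3-ol | CC(C)(O[Si](CC)(CC)CC)[C@H]1Oc2ccccc2[C@@H]1O
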